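## Structural features

The target joins C6′ of a 2-methoxy-3,5-dimethyl-4H-pyran-4-one to the quaternary carbon C1 of a 1,3,5-trimethylcyclohexa-2,4-diene (C2=C3 and C4=C5; methyl groups on C1, C3 and C5). The neighbouring ring carbon C6 carries one hydrogen and an (E)-4-oxopent-2-en-2-yl chain (C7 to C10, methyl on C7, ketone at C9). C1 and C6 are the only stereocentres; they are adjacent, both S, and the pyranone and the side chain lie on the same ring face. The diene is the most fragile part: protonation at C2 gives an allyl cation that is tertiary at both ends, and proton loss from C6 would then move the diene and erase that stereocentre. Strong acids, π-acidic metals and long heating must therefore be kept away from it. The C6 hydrogen is allylic, is γ to the enone, and is α to any C7 ketone intermediate, so it is also base-labile. The methoxypyranone needs the correct O-methylation regiochemistry and the enone must be E. The real difficulty is an all-carbon quaternary centre bearing a heteroaryl ring next to a tertiary centre, cis and in absolute sense, on a ring that cannot be corrected by equilibration. The key step uses the fact that C1 and C6, flanked by C2 to C5, map onto the alkene of an α-methylbutenolide: its carbonyl carbon becomes C6′ and its γ-carbon with the methyl group becomes C7.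

## Logic of the disconnections

The enone of 24 is redrawn as the propargylic alcohol 23 (oxygen moved from C9 back to C7), and C7–C8 of 23 is cut to give 21 and 22. C7 carries oxygen in every earlier compound, so a C7 ketone is the natural electrophile and C8 to C10 come from a commercial reagent. This avoids olefinating a hindered ketone. The forward steps must add to a ketone whose α-hydrogen is allylic without enolising it, and must move oxygen without Brønsted acids or π-acids.

The C7 carbonyl of 21 is taken back to the alcohol 20 and its silyl ether 19 (C7–O–Si bond). C7 stays a protected alcohol while the heterocycle is made, because a C7 ketone would stand 1,4 to the acyl carbon on C1 and invite aldol ring closure and epimerisation at C6. The protecting group must survive hydride, a strong carbon base, hypervalent iodine, DBU and methyl triflate, and leave under buffered fluoride.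

In 19 the O–CH3 bond is cut (18), then the ring bond O1′–C2′ (17), then the oxidation level of C6′ is lowered (16), and finally C5′–C6′ is cut to give 13 and 15, the latter made from 14. Carbons C2′ to C5′ with both methyl groups are already present in 14. The one bond to the crowded C1 neighbourhood is made at the aldehyde level, the most reactive acyl level. The aldehyde must accept a secondary carbanion, and the methylation of 18 must occur at the lactone carbonyl oxygen with the acid by-product intercepted.

13 is traced through 12 (C–N for C–H at the acyl carbon) and 11 (O–Si bond) to 10 by reconnecting the acyl carbon on C1 to the oxygen on C7. The two groups are 1,4-related and cis, which is a γ-lactone, so two functional groups and their relative placement collapse into one ring. The forward step must open a hindered cis-fused lactone and capture the alkoxide before it can close again.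

The C2=C3–C4=C5 diene of 10 is replaced by a C3=C4 alkene with oxygen on C2 and hydrogen on C5 (9, then 8 and 7 by changing the group on oxygen). This is the retron of a cycloaddition with a 1-oxygenated diene, and the sensitive diene then appears only after the ring exists. The two groups to be removed are trans on the ring, as the diene geometry dictates. Acid is excluded because 10 protonates more easily than 7 ionises, so a palladium π-allyl elimination is used.

C1–C2 and C5–C6 of 7 are cut together to give 4 and 6. This is the largest simplification: a bicycle with five stereocentres becomes two small fragments, one of them carrying the only stereocentre that is bought. The forward step needs the silyloxy carbon to bond to the α-carbon of 4, approach anti to the C7 methyl group, and enough reactivity from a trisubstituted dienophile. A stereochemical check shows that S at C7 of 4 with anti approach gives the C1 and C6 configuration of 24.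

The ring alkene of 4 is cut (3), then the ester C–O bond (1 and 2). This gives 4 in two steps with the stereocentre taken unchanged from 1. The ring closure must engage a 1,1-disubstituted acrylate.

The O–Si bond of 6 is cut to give 5. γ-Deprotonation must give the 1E,3E geometry.

## Other disconnections considered

Alternative 1: The cut is C6–C7 together with the C1–methyl bond, on an aromatic ring. In THF with DMPU the alkenyllithium A2 would add to an ortho carbon of the (4R)-isopropyl oxazoline A1, and MeI would alkylate the aza-enolate at the ipso carbon, anti to the new substituent, to give A3.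
- In favour: two bonds, both stereocentres, the diene in its final position and the E-alkene arrive in one operation from an arene. To a ring with C1 and C6 defined it is better than the chosen plan on step count (about three steps against seven), and it avoids the enone construction of steps 16 and 17.
- Against: such additions to simple phenyl oxazolines are dependable with secondary and tertiary alkyllithiums; an sp2 nucleophile is less reactive and would compete with ortho-lithiation. The ortho carbon is flanked by a methyl-bearing carbon. Absolute control rests on a remote auxiliary centre. Converting the oxazoline to the acyl level and hydrolysing the dioxolane both need acid or strong alkylating agents in the presence of the diene.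
- Comparison: it equals the chosen plan in giving the cis arrangement by a trans addition. It is weaker in precedent for the key step and in late-stage acid exposure. Both need about six further steps for the pyranone.

Alternative 2: The cut is C6–C7, with C7 tethered through an ester to the acyl carbon on C1. With Pd2(dba)3, BINAP and Ag3PO4 the alkenyl iodide of the achiral ester A4 would add to zerovalent palladium, insert into one enantiotopic ring alkene (6-exo) and lose a hydride toward C4 to give A5.
- In favour: the stereocentres come from a catalyst and an achiral precursor. The tether enforces the cis relationship, equal to the lactone logic of the chosen plan. The alkene geometry is inherited from the iodide, which is better than the thermodynamic control of step 17. The diene forms directly.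
- Against: insertion puts palladium on a methyl-bearing carbon, so it is slow and can eliminate toward the methyl group. Enantioselectivity on this substitution pattern is uncertain. The C7 methyl arrives as a lactone CH2–O that must later be deoxygenated at an allylic position, and the ketal again needs acid.
- Comparison: it is shorter to the carbocycle than the chosen plan, but longer and riskier afterwards.

Alternative 3: The cut is C3–C4. PtCl2 or (Ph3P)AuNTf2 would activate the propynyl group of the enyne lactone A6, the CH2 terminus of the cis isopropenyl group would attack the distal alkyne carbon (6-endo-dig), and proton loss from C4 with protodemetalation at C2 would give A7, which is the same compound as 10.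
- In favour: it is an isomerisation under neutral conditions with no leaving-group chemistry. It would replace steps 4 to 7 by one step and join the chosen route at 10, so everything downstream is equal.
- Against: A6 needs a quaternary centre carrying an alkynyl group cis to the isopropenyl group, which is harder to make than 7. 1,5-Enynes with divalent platinum or monovalent gold often give bicyclo[3.1.0]hexenes instead, and the site of proton loss is not secured. The product diene would sit with a π-acid.
- Comparison: it is better in atom economy and in the key-step count. It is weaker in access to the precursor and in chemoselectivity.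

Key step: step 4

Assumption: step 3 is taken to give mainly the 1E,3E isomer of 6; minor geometric isomers cannot reach the s-cis form and pass through step 4 unchanged.

## Route

Step 1
Reactants: 1 (S)-but-3-en-2-ol; 2 methacryloyl chloride
Product: 3 (S)-but-3-en-2-yl methacrylate
Conditions: Et3N, DMAP (cat.), CH2Cl2, 0 °C → rt
Reagents that add atoms: none
Why: Acylation of a secondary alcohol by an acid chloride under nucleophilic catalysis; the C–O bond of the stereocentre is not broken, so it stays S.

Step 2
Reactants: 3 (S)-but-3-en-2-yl methacrylate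
Product: 4 (S)-3,5-dimethylfuran-2(5H)-one
Conditions: (H2IMes)(PCy3)Cl2Ru=CHPh (second-generation Grubbs catalyst, 5 mol%), CH2Cl2 (0.02 M), 40 °C
Reagents that add atoms: none
Why: Ring-closing metathesis: the ruthenium carbene loads on the monosubstituted alkene and closes onto the 1,1-disubstituted acrylate with loss of ethene; dilution suppresses dimerisation and the stereocentre is untouched.

Step 3
Reactants: 5 (E)-2-methylpent-2-enal
Product: 6 (1E,3E)-1-(tert-butyldimethylsilyloxy)-2-methylpenta-1,3-diene
Conditions: TBSOTf, Et3N, Et2O, 0 °C → rt
Reagents that add atoms: tert-butyldimethylsilyl trifluoromethanesulfonate, CC(C)(C)[Si](C)(C)OS(=O)(=O)C(F)(F)F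
Why: O-Silylation of the enal and γ-deprotonation of the silyloxocarbenium ion by the amine (silyl dienol ether formation); the s-trans enal should give mainly the 1E,3E diene.

Step 4
Reactants: 4 (S)-3,5-dimethylfuran-2(5H)-one; 6 (1E,3E)-1-(tert-butyldimethylsilyloxy)-2-methylpenta-1,3-diene
Product: 7 (3S,3aR,4R,7S,7aR)-7-(tert-butyldimethylsilyloxy)-3,4,6,7a-tetramethyl-3a,4,7,7a-tetrahydroisobenzofuran-1(3H)-one (endo adduct; in target locants 1R,2S,5R,6R,7S)
Conditions: 6 (3 equiv), BHT (cat.), CH2Cl2, 13 kbar, 40 °C
Reagents that add atoms: none
Why: Normal-electron-demand Diels–Alder reaction, concerted but asynchronous: the methyl-bearing diene terminus remote from oxygen has the largest HOMO coefficient and bonds first to the β-carbon of 4 (C5–C6), and the silyloxy carbon then closes onto the α-carbon (C1–C2). The closest known reaction type is the cycloaddition of 1-silyloxy dienes to γ-substituted butenolides; high pressure is chosen because the α-methyl group makes 4 sluggish and the activation volume is strongly negative. The six-membered carbocycle is closed by the two-bond [4+2] addition itself, suprafacial on both partners, so it is cis-fused to the lactone. C1 and C6 are set by approach of the diene to the face of 4 opposite the C7 methyl group (control by the existing S centre), and their cis relationship follows from the ring alkene. C2 and C5 are set by the endo transition state and the E,E geometry of 6, which place the silyloxy group and the C5 methyl cis to each other; both centres become planar in step 7, so an exo component is harmless. The step needs ortho regiochemistry, secured by the oxygen donor against the lactone carbonyl, and π-facial selectivity, secured by the γ-methyl group; BHT suppresses radical oligomerisation of the diene.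

Step 5
Reactants: 7 (3S,3aR,4R,7S,7aR)-7-(tert-butyldimethylsilyloxy)-3,4,6,7a-tetramethyl-3a,4,7,7a-tetrahydroisobenzofuran-1(3H)-one
Product: 8 (3S,3aR,4R,7S,7aR)-7-hydroxy-3,4,6,7a-tetramethyl-3a,4,7,7a-tetrahydroisobenzofuran-1(3H)-one
Conditions: 48% aq. HF, MeCN, 0 °C → rt
Reagents that add atoms: none
Why: Acidic fluoride cleavage of the silyl ether; acid is preferred to basic fluoride so that the β-hydroxy lactone cannot undergo retro-aldol cleavage, and no stereocentre is touched.

Step 6
Reactants: 8 (3S,3aR,4R,7S,7aR)-7-hydroxy-3,4,6,7a-tetramethyl-3a,4,7,7a-tetrahydroisobenzofuran-1(3H)-one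
Product: 9 (3S,3aR,4R,7S,7aR)-7-(methoxycarbonyloxy)-3,4,6,7a-tetramethyl-3a,4,7,7a-tetrahydroisobenzofuran-1(3H)-one
Conditions: ClCO2Me, pyridine, DMAP, CH2Cl2, 0 °C → rt
Reagents that add atoms: methyl chloroformate, COC(=O)Cl
Why: Acylation of the hindered allylic alcohol by a small chloroformate under DMAP catalysis installs the leaving group for palladium with retention at C2.

Step 7
Reactants: 9 (3S,3aR,4R,7S,7aR)-7-(methoxycarbonyloxy)-3,4,6,7a-tetramethyl-3a,4,7,7a-tetrahydroisobenzofuran-1(3H)-one
Product: 10 (3S,3aR,7aS)-3,4,6,7a-tetramethyl-3a,7a-dihydroisobenzofuran-1(3H)-one (in target locants 1S,6R,7S)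
Conditions: Pd(PPh3)4 (5 mol%), 1,4-dioxane, 100 °C
Reagents that add atoms: none
Why: Palladium-catalysed 1,4-elimination of an allylic carbonate (Tsuji–Trost ionisation followed by β-hydride elimination): zerovalent palladium displaces the carbonate with inversion, which puts the metal of the C2–C4 π-allyl complex on the face that carries the C5 hydrogen, and syn β-hydride elimination gives C4=C5. Methoxide from decarboxylation removes the hydride as methanol, so no acid is present and C1, C6 and C7 are untouched.

Step 8
Reactants: 10 (3S,3aR,7aS)-3,4,6,7a-tetramethyl-3a,7a-dihydroisobenzofuran-1(3H)-one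
Product: 12 (1S,6R)-N-methoxy-N,1,3,5-tetramethyl-6-[(S)-1-(triethylsilyloxy)ethyl]cyclohexa-2,4-diene-1-carboxamide, via chloromagnesium alkoxide of the ring-opened hydroxy amide 11 (not isolated)
Conditions: MeNH(OMe)·HCl, i-PrMgCl, THF, −20 → 0 °C; then TESCl, imidazole, DMAP, 0 °C → rt
Reagents that add atoms: N,O-dimethylhydroxylamine hydrochloride, CNOC.Cl; chlorotriethylsilane, CC[Si](Cl)(CC)CC
Why: Aminolysis of the lactone by the magnesium amide of N,O-dimethylhydroxylamine (Weinreb amide formation), then silylation of the magnesium alkoxide in the same flask, so that the free hydroxy amide, which would close back to the lactone, never exists; the C7–O bond is not broken and C7 stays S.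

Step 9
Reactants: 12 (1S,6R)-N-methoxy-N,1,3,5-tetramethyl-6-[(S)-1-(triethylsilyloxy)ethyl]cyclohexa-2,4-diene-1-carboxamide
Product: 13 (1S,6R)-1,3,5-trimethyl-6-[(S)-1-(triethylsilyloxy)ethyl]cyclohexa-2,4-diene-1-carbaldehyde
Conditions: i-Bu2AlH, THF, −78 °C; aq. KNaC4H4O6
Reagents that add atoms: none
Why: Hydride reduction of a Weinreb amide stops at the chelated tetrahedral intermediate and releases the aldehyde on work-up; the aldehyde has no α-hydrogen and cannot epimerise.

Step 10
Reactants: 13 (1S,6R)-1,3,5-trimethyl-6-[(S)-1-(triethylsilyloxy)ethyl]cyclohexa-2,4-diene-1-carbaldehyde; 14 methyl 2-methyl-3-oxopentanoate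
Product: 16 methyl 5-hydroxy-2,4-dimethyl-3-oxo-5-{(1S,6R)-1,3,5-trimethyl-6-[(S)-1-(triethylsilyloxy)ethyl]cyclohexa-2,4-dien-1-yl}pentanoate (diastereomer mixture at the three chain centres), via sodium lithium dianion of the keto ester 15 (not isolated)
Conditions: 14, NaH, THF, 0 °C; n-BuLi, 0 °C; then 13, −78 → −40 °C; aq. NH4Cl
Reagents that add atoms: none
Why: Aldol addition of the γ-carbon of a β-keto ester dianion to a non-enolisable aldehyde; the new chain stereocentres are formed without control and are all removed in steps 11 and 12.

Step 11
Reactants: 16 methyl 5-hydroxy-2,4-dimethyl-3-oxo-5-{(1S,6R)-1,3,5-trimethyl-6-[(S)-1-(triethylsilyloxy)ethyl]cyclohexa-2,4-dien-1-yl}pentanoate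
Product: 17 methyl 2,4-dimethyl-3,5-dioxo-5-{(1S,6R)-1,3,5-trimethyl-6-[(S)-1-(triethylsilyloxy)ethyl]cyclohexa-2,4-dien-1-yl}pentanoate
Conditions: Dess–Martin periodinane, NaHCO3, CH2Cl2, rt
Reagents that add atoms: none
Why: Dess–Martin oxidation of the secondary alcohol under bicarbonate buffer gives the β,δ-diketo ester without acid reaching the diene or the silyl ether.

Step 12
Reactants: 17 methyl 2,4-dimethyl-3,5-dioxo-5-{(1S,6R)-1,3,5-trimethyl-6-[(S)-1-(triethylsilyloxy)ethyl]cyclohexa-2,4-dien-1-yl}pentanoate
Product: 18 4-hydroxy-3,5-dimethyl-6-{(1S,6R)-1,3,5-trimethyl-6-[(S)-1-(triethylsilyloxy)ethyl]cyclohexa-2,4-dien-1-yl}-2H-pyran-2-one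
Conditions: DBU, toluene, rt → 60 °C
Reagents that add atoms: none
Why: Base-mediated cyclisation: the enol oxygen of the ketone next to C1 attacks the ester (6-exo-trig lactonisation), methanol leaves and tautomerisation gives the 4-hydroxy-2-pyranone.

Step 13
Reactants: 18 4-hydroxy-3,5-dimethyl-6-{(1S,6R)-1,3,5-trimethyl-6-[(S)-1-(triethylsilyloxy)ethyl]cyclohexa-2,4-dien-1-yl}-2H-pyran-2-one
Product: 19 2-methoxy-3,5-dimethyl-6-{(1S,6R)-1,3,5-trimethyl-6-[(S)-1-(triethylsilyloxy)ethyl]cyclohexa-2,4-dien-1-yl}-4H-pyran-4-one
Conditions: MeOTf, 2,6-di-tert-butyl-4-methylpyridine, CH2Cl2, 0 °C → rt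
Reagents that add atoms: methyl trifluoromethanesulfonate, COS(=O)(=O)C(F)(F)F
Why: A hard methylating agent alkylates the neutral 4-hydroxy-2-pyranone at its lactone carbonyl oxygen to a 2-methoxy-4-hydroxypyrylium ion, which the hindered pyridine deprotonates to the 2-methoxy-4-pyranone; the same base keeps triflic acid away from the diene and the silyl ether.

Step 14
Reactants: 19 2-methoxy-3,5-dimethyl-6-{(1S,6R)-1,3,5-trimethyl-6-[(S)-1-(triethylsilyloxy)ethyl]cyclohexa-2,4-dien-1-yl}-4H-pyran-4-one
Product: 20 6-{(1S,6R)-6-[(S)-1-hydroxyethyl]-1,3,5-trimethylcyclohexa-2,4-dien-1-yl}-2-methoxy-3,5-dimethyl-4H-pyran-4-one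
Conditions: HF·pyridine, pyridine, THF, 0 °C → rt
Reagents that add atoms: none
Why: Buffered fluoride cleavage of the triethylsilyl ether; the pyranone and the diene should not react under these nearly neutral conditions.

Step 15
Reactants: 20 6-{(1S,6R)-6-[(S)-1-hydroxyethyl]-1,3,5-trimethylcyclohexa-2,4-dien-1-yl}-2-methoxy-3,5-dimethyl-4H-pyran-4-one
Product: 21 6-[(1S,6R)-6-acetyl-1,3,5-trimethylcyclohexa-2,4-dien-1-yl]-2-methoxy-3,5-dimethyl-4H-pyran-4-one
Conditions: Dess–Martin periodinane, NaHCO3, CH2Cl2, 0 °C → rt
Reagents that add atoms: none
Why: Dess–Martin oxidation under buffer gives the methyl ketone without acid or base that could enolise it toward C6.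

Step 16
Reactants: 21 6-[(1S,6R)-6-acetyl-1,3,5-trimethylcyclohexa-2,4-dien-1-yl]-2-methoxy-3,5-dimethyl-4H-pyran-4-one; 22 1-propynylmagnesium bromide
Product: 23 6-[(1S,6R)-6-(2-hydroxypent-3-yn-2-yl)-1,3,5-trimethylcyclohexa-2,4-dien-1-yl]-2-methoxy-3,5-dimethyl-4H-pyran-4-one (both C7 epimers)
Conditions: 22, CeCl3, THF, −78 °C; aq. NH4Cl
Reagents that add atoms: none
Why: 1,2-Addition of the weakly basic alkynylcerium reagent to the ketone should outrun enolisation at C6 and leave the vinylogous-ester carbonyl of the pyranone alone; the uncontrolled C7 centre is destroyed in step 17.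

Step 17
Reactants: 23 6-[(1S,6R)-6-(2-hydroxypent-3-yn-2-yl)-1,3,5-trimethylcyclohexa-2,4-dien-1-yl]-2-methoxy-3,5-dimethyl-4H-pyran-4-one
Product: 24 2-methoxy-3,5-dimethyl-6-{(1S,6S)-1,3,5-trimethyl-6-[(E)-4-oxopent-2-en-2-yl]cyclohexa-2,4-dien-1-yl}-4H-pyran-4-one (target)
Conditions: VO(OSiPh3)3 (10 mol%), Ph3SiOH (20 mol%), toluene, 80 °C
Reagents that add atoms: none
Why: Meyer–Schuster rearrangement through an ester of pentavalent vanadium: the propargyl vanadate undergoes a [3,3] shift to an allenyl vanadate, and protonolysis with tautomerisation gives the enone without Brønsted acid or π-acid near the diene. The E isomer should prevail because the Z isomer would hold the ring cis to the acetyl group; the C6 descriptor changes from R to S only because the CIP rank of C7 changes.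

## Compound list

1 | (S)-but-3-en-2-ol | C[C@H](O)C=C | starting material
2 | methacryloyl chloride | CC(=C)C(=O)Cl | starting material
3 | (S)-but-3-en-2-yl methacrylate | C[C@H](OC(=O)C(C)=C)C=C | intermediate
4 | (S)-3,5-dimethylfuran-2(5H)-one | CC1=C[C@H](C)OC1=O | intermediate
5 | (E)-2-methylpent-2-enal | CC/C=C(\C)C=O | starting material
6 | (1E,3E)-1-(tert-butyldimethylsilyloxy)-2-methylpenta-1,3-diene | C/C=C/C(C)=C/O[Si](C)(C)C(C)(C)C | intermediate
7 | (3S,3aR,4R,7S,7aR)-7-(tert-butyldimethylsilyloxy)-3,4,6,7a-tetramethyl-3a,4,7,7a-tetrahydroisobenzofuran-1(3H)-one | O=C1[C@@]2(C)[C@@H](O[Si](C)(C)C(C)(C)C)C(C)=C[C@@H](C)[C@H]2[C@H](C)O1 | intermediate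
8 | (3S,3aR,4R,7S,7aR)-7-hydroxy-3,4,6,7a-tetramethyl-3a,4,7,7a-tetrahydroisobenzofuran-1(3H)-one | O=C1[C@@]2(C)[C@@H](O)C(C)=C[C@@H](C)[C@H]2[C@H](C)O1 | intermediate
9 | (3S,3aR,4R,7S,7aR)-7-(methoxycarbonyloxy)-3,4,6,7a-tetramethyl-3a,4,7,7a-tetrahydroisobenzofuran-1(3H)-one | O=C1[C@@]2(C)[C@@H](OC(=O)OC)C(C)=C[C@@H](C)[C@H]2[C@H](C)O1 | intermediate
10 | (3S,3aR,7aS)-3,4,6,7a-tetramethyl-3a,7a-dihydroisobenzofuran-1(3H)-one | O=C1[C@@]2(C)C=C(C)C=C(C)[C@H]2[C@H](C)O1 | intermediate
11 | chloromagnesium (S)-1-{(1R,6S)-6-[methoxy(methyl)carbamoyl]-2,4,6-trimethylcyclohexa-2,4-dien-1-yl}ethoxide | CON(C)C(=O)[C@@]1(C)C=C(C)C=C(C)[C@H]1[C@H](C)O[Mg]Cl | intermediate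
12 | (1S,6R)-N-methoxy-N,1,3,5-tetramethyl-6-[(S)-1-(triethylsilyloxy)ethyl]cyclohexa-2,4-diene-1-carboxamide | CON(C)C(=O)[C@@]1(C)C=C(C)C=C(C)[C@H]1[C@H](C)O[Si](CC)(CC)CC | intermediate
13 | (1S,6R)-1,3,5-trimethyl-6-[(S)-1-(triethylsilyloxy)ethyl]cyclohexa-2,4-diene-1-carbaldehyde | O=C[C@@]1(C)C=C(C)C=C(C)[C@H]1[C@H](C)O[Si](CC)(CC)CC | intermediate
14 | methyl 2-methyl-3-oxopentanoate | CCC(=O)C(C)C(=O)OC | starting material
15 | sodium lithium dianion (dienolate) of methyl 2-methyl-3-oxopentanoate | CC=C([O-])C(C)=C([O-])OC.[Na+].[Li+] | intermediate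
16 | methyl 5-hydroxy-2,4-dimethyl-3-oxo-5-{(1S,6R)-1,3,5-trimethyl-6-[(S)-1-(triethylsilyloxy)ethyl]cyclohexa-2,4-dien-1-yl}pentanoate | COC(=O)C(C)C(=O)C(C)C(O)[C@@]1(C)C=C(C)C=C(C)[C@H]1[C@H](C)O[Si](CC)(CC)CC | intermediate
17 | methyl 2,4-dimethyl-3,5-dioxo-5-{(1S,6R)-1,3,5-trimethyl-6-[(S)-1-(triethylsilyloxy)ethyl]cyclohexa-2,4-dien-1-yl}pentanoate | COC(=O)C(C)C(=O)C(C)C(=O)[C@@]1(C)C=C(C)C=C(C)[C@H]1[C@H](C)O[Si](CC)(CC)CC | intermediate
18 | 4-hydroxy-3,5-dimethyl-6-{(1S,6R)-1,3,5-trimethyl-6-[(S)-1-(triethylsilyloxy)ethyl]cyclohexa-2,4-dien-1-yl}-2H-pyran-2-one | O=C1OC(=C(C)C(O)=C1C)[C@@]2(C)C=C(C)C=C(C)[C@H]2[C@H](C)O[Si](CC)(CC)CC | intermediate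
19 | 2-methoxy-3,5-dimethyl-6-{(1S,6R)-1,3,5-trimethyl-6-[(S)-1-(triethylsilyloxy)ethyl]cyclohexa-2,4-dien-1-yl}-4H-pyran-4-one | COc1oc([C@@]2(C)C=C(C)C=C(C)[C@H]2[C@H](C)O[Si](CC)(CC)CC)c(C)c(=O)c1C | intermediate
20 | 6-{(1S,6R)-6-[(S)-1-hydroxyethyl]-1,3,5-trimethylcyclohexa-2,4-dien-1-yl}-2-methoxy-3,5-dimethyl-4H-pyran-4-one | COc1oc([C@@]2(C)C=C(C)C=C(C)[C@H]2[C@H](C)O)c(C)c(=O)c1C | intermediate
21 | 6-[(1S,6R)-6-acetyl-1,3,5-trimethylcyclohexa-2,4-dien-1-yl]-2-methoxy-3,5-dimethyl-4H-pyran-4-one | COc1oc([C@@]2(C)C=C(C)C=C(C)[C@H]2C(C)=O)c(C)c(=O)c1C | intermediate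
22 | 1-propynylmagnesium bromide | CC#C[Mg]Br | starting material
23 | 6-[(1S,6R)-6-(2-hydroxypent-3-yn-2-yl)-1,3,5-trimethylcyclohexa-2,4-dien-1-yl]-2-methoxy-3,5-dimethyl-4H-pyran-4-one (C7 epimers) | COc1oc([C@@]2(C)C=C(C)C=C(C)[C@H]2C(C)(O)C#CC)c(C)c(=O)c1C | intermediate
24 | 2-methoxy-3,5-dimethyl-6-{(1S,6S)-1,3,5-trimethyl-6-[(E)-4-oxopent-2-en-2-yl]cyclohexa-2,4-dien-1-yl}-4H-pyran-4-one | COc1oc([C@@]2(C)C=C(C)C=C(C)[C@H]2/C(C)=C/C(C)=O)c(C)c(=O)c1C | target

## Step count and least certain steps

Total: 17 steps. Longest linear sequence: 16 steps (steps 1, 2 and 4 to 17, from 1); step 3 is a one-step branch.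

Step 4 (key step). The cycloaddition may stall, because 4 is a trisubstituted dienophile carrying a deactivating α-methyl group and 6 has a substituted terminus. During a long reaction the diene may then be lost to oligomerisation, hydrolysis or geometric isomerisation. Fallback: do the cycloaddition on the dienophile without the α-methyl group and add the methyl group afterwards.
- It sets out from 1, which is acylated with acryloyl chloride to (S)-but-3-en-2-yl acrylate F1.
- Ring-closing metathesis as in step 2 gives (S)-5-methylfuran-2(5H)-one F2.
- F2 is far more reactive toward 6 and should give the cis-fused des-methyl adduct F3 by the same anti, ortho, endo mode.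
- Deprotonation with LiN(i-Pr)2 in THF at −78 °C and alkylation with MeI on the convex face, anti to the C2 silyloxy group, returns to the route at 7. The low temperature is needed to hold back β-elimination of the silyloxy group from the enolate.

Step 7. Ionisation of the neopentyl-type, 2-substituted allylic carbonate may be slow. A palladium hydride may re-add to the product and walk the diene toward C6. Methoxide may capture the π-allyl complex as an allylic ether. Fallback: a buffered cationic elimination. It sets out from 8, which is treated with Tf2O and 2,6-di-tert-butyl-4-methylpyridine in CH2Cl2 at −78 → 0 °C. The allylic triflate F4, not isolated, ionises, and the hindered base removes the C5 proton and keeps the product from being re-protonated; the sequence returns at 10.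

Step 8. Attack of the magnesium amide on the hindered lactone carbonyl may be incomplete. The cis arrangement next to a quaternary centre favours re-closure of the hydroxy amide if silylation lags. Fallback: an irreversible reductive opening. It sets out from 10, which LiAlH4 in THF reduces to the diol F5. TESCl and imidazole give the bis(triethylsilyl) ether F6. Swern oxidation (oxalyl chloride, DMSO, Et3N, −78 → −30 °C) cleaves and oxidises only the primary silyl ether and returns at 13.

Step 13. Methylation may occur at the C4′ oxygen if the pyranone reacts as its anion, giving the isomeric 4-methoxy-2-pyranone. If buffering is imperfect, acid may move the ring diene or remove the silyl ether. Fallback: skip the hydroxypyranone. It sets out from 17, which is cyclodehydrated with Ph3P and CCl4 in THF in the presence of a hindered pyridine base. The ester methoxy group is retained and the sequence returns at 19; it makes no compound outside the list (entry F0).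

Step 17. The shift may give an E/Z mixture. The tertiary alcohol may dehydrate to an enyne. The pyranone may bind the vanadium centre and slow the catalysis, and the longer heating then needed may allow a 1,5-hydrogen shift in the diene. Fallback: an oxidative allylic transposition. It sets out from 21, to which CH3CH=CHMgBr with CeCl3 in THF at −78 °C adds to give the tertiary allylic alcohol F7. Buffered pyridinium chlorochromate [C5H5NH][CrO3Cl] with NaOAc in CH2Cl2 (Babler–Dauben oxidation, [3,3] shift of the ester of hexavalent chromium, then oxidation) returns at 24.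

## Further compounds

F1 | step 4 | (S)-but-3-en-2-yl acrylate | C[C@H](OC(=O)C=C)C=C
F2 | step 4 | (S)-5-methylfuran-2(5H)-one | O=C1C=C[C@H](C)O1
F3 | step 4 | (3S,3aR,4R,7R,7aR)-7-(tert-butyldimethylsilyloxy)-3,4,6-trimethyl-3a,4,7,7a-tetrahydroisobenzofuran-1(3H)-one (cis-fused, C1 hydrogen in place of the C1 methyl of 7) | O=C1[C@H]2[C@@H](O[Si](C)(C)C(C)(C)C)C(C)=C[C@@H](C)[C@H]2[C@H](C)O1
F4 | step 7 | allylic trifluoromethanesulfonate of 8 (triflate on the C2 oxygen, configuration as in 8) | O=C1[C@@]2(C)[C@@H](OS(=O)(=O)C(F)(F)F)C(C)=C[C@@H](C)[C@H]2[C@H](C)O1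
F5 | step 8 | (S)-1-[(1R,6S)-6-(hydroxymethyl)-2,4,6-trimethylcyclohexa-2,4-dien-1-yl]ethanol | OC[C@@]1(C)C=C(C)C=C(C)[C@H]1[C@H](C)O
F6 | step 8 | bis(triethylsilyl) ether of F5 | CC[Si](CC)(CC)OC[C@@]1(C)C=C(C)C=C(C)[C@H]1[C@H](C)O[Si](CC)(CC)CC
F0 | step 13 | none | none
F7 | step 17 | 6-{(1S,6R)-6-[(E)-2-hydroxypent-3-en-2-yl]-1,3,5-trimethylcyclohexa-2,4-dien-1-yl}-2-methoxy-3,5-dimethyl-4H-pyran-4-one (C7 epimers) | COc1oc([C@@]2(C)C=C(C)C=C(C)[C@H]2C(C)(O)/C=C/C)c(C)c(=O)c1C
A1 | alternative 1 | (R)-2-(3,5-dimethylphenyl)-4-isopropyl-4,5-dihydrooxazole | CC(C)[C@@H]1COC(=N1)c2cc(C)cc(C)c2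
A2 | alternative 1 | [1-(2-methyl-1,3-dioxolan-2-yl)prop-1-en-2-yl]lithium, lithium trans to the dioxolane carbon | [Li]/C(C)=C/C1(C)OCCO1
A3 | alternative 1 | 5-alkenyl-6-methyl-6-oxazolinylcyclohexa-1,3-diene (product of the dearomatising addition and methylation) | CC(C)[C@@H]1COC(=N1)[C@@]2(C)C=C(C)C=C(C)[C@H]2/C(C)=C/C3(C)OCCO3
A4 | alternative 2 | (E)-2-iodo-3-(2-methyl-1,3-dioxolan-2-yl)allyl 1,3,5-trimethylcyclohexa-2,5-diene-1-carboxylate | CC1=CC(C)(C=C(C)C1)C(=O)OC/C(I)=C\C2(C)OCCO2
A5 | alternative 2 | cis-fused alkylidene δ-lactone of the trimethylcyclohexadiene (Heck product) | O=C1[C@@]2(C)C=C(C)C=C(C)[C@H]2/C(CO1)=C/C3(C)OCCO3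
A6 | alternative 3 | 3,5-dimethyl-4-(prop-1-en-2-yl)-3-(prop-1-yn-1-yl)dihydrofuran-2(3H)-one, propynyl and isopropenyl cis, isopropenyl and C5 methyl trans | O=C1[C@@](C)(C#CC)[C@@H](C(C)=C)[C@H](C)O1
A7 | alternative 3 | (3S,3aR,7aS)-3,4,6,7a-tetramethyl-3a,7a-dihydroisobenzofuran-1(3H)-one (identical with 10) | O=C1[C@@]2(C)C=C(C)C=C(C)[C@H]2[C@H](C)O1
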